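The γ-lactone (ring B: C7, C8, O, C12, C11) is fused to the ten-membered carbocycle (ring A) through C7–C8, and O8 already carries the carboxyl carbon C12. The route keeps O8–C12 intact as a phenyl carbonate on an acyclic chain and closes both rings at once: a SmI2-triggered radical–polar crossover joins C8 to C7 (ring A) and C11 to C12 (ring B) and sets C7 and C8. The precursor is an acyclic 1-haloalkyl phenyl carbonate (C8) whose far end is an (E)-vinylphosphonate (C7=C11) beside the preset C6 carbinol; the phosphonate is then exchanged for the C11=C13 methylene by Horner–Wadsworth–Emmons reaction.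

Key step: step 15

Remark: germacrane numbering is used throughout (C1–C10 ring A, C11/C12/C13 lactone unit, C14 acetoxymethyl carbon on C10, C15 methyl on C4). C6 is carried as the (6S) epimer and inverted in the final esterification; this rests on the assumption that the C8 radical enters anti to the C6 silyloxy group.

Step 1
Reactants: 1 geraniol
Product: 2 (2S,3S)-2,3-epoxygeraniol
Conditions: Ti(OiPr)4 (5 mol %), L-(+)-diethyl tartrate (6 mol %), t-BuOOH, 4 Å sieves, CH2Cl2, −20 °C
Reagents that add atoms: tert-butyl hydroperoxide CC(C)(C)OO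
Why: Sharpless asymmetric epoxidation of the allylic alcohol, in which the L-(+)-tartrate catalyst delivers oxygen to the face that gives the (2S,3S)-epoxide and so fixes the later C4 center.

Step 2
Reactants: 2 (2S,3S)-2,3-epoxygeraniol
Product: 3 (3S)-3,7-dimethyloct-6-ene-1,3-diol
Conditions: NaAlH2(OCH2CH2OMe)2 (Red-Al), THF, 0 °C
Reagents that add atoms: none
Why: Hydroxyl-directed hydride opening of the 2,3-epoxy alcohol at C2 (intramolecular delivery from the alkoxyaluminate) gives the 1,3-diol and leaves the tertiary carbinol center untouched.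

Step 3
Reactants: 3 (3S)-3,7-dimethyloct-6-ene-1,3-diol
Product: 4 (3S)-3,7-dimethyl-1,3-bis(triethylsilyloxy)oct-6-ene
Conditions: TESOTf (2.5 equiv), 2,6-lutidine, CH2Cl2, −78 to 0 °C
Reagents that add atoms: triethylsilyl triflate CC[Si](CC)(CC)OS(=O)(=O)C(F)(F)F
Why: Silyl ether formation with the silyl triflate protects both the primary and the hindered tertiary hydroxyl.

Step 4
Reactants: 4 (3S)-3,7-dimethyl-1,3-bis(triethylsilyloxy)oct-6-ene
Product: 5 (3S)-3,7-dimethyl-3-(triethylsilyloxy)oct-6-enal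
Conditions: (COCl)2, DMSO, CH2Cl2, −78 to −30 °C; Et3N
Reagents that add atoms: none
Why: Under Swern oxidation conditions a primary triethylsilyl ether is cleaved and oxidised in place to the aldehyde (C6) while the tertiary silyl ether survives.

Step 5
Reactants: 5 (3S)-3,7-dimethyl-3-(triethylsilyloxy)oct-6-enal; 6 diethyl ethynylphosphonate
Product: 7 diethyl [(3S,5S)-3-hydroxy-5,9-dimethyl-5-(triethylsilyloxy)dec-8-en-1-yn-1-yl]phosphonate
Conditions: (R,R)-ProPhenol (20 mol %), Me2Zn (3 equiv), toluene, 4 °C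
Reagents that add atoms: none
Why: Zinc–ProPhenol-catalysed asymmetric alkynylation of the aldehyde, in which the chiral dinuclear zinc complex delivers the zinc acetylide to the Re face and sets the (6S) carbinol by reagent control (the antipodal ligand gives the epimer should the sense prove opposite).

Step 6
Reactants: 7 diethyl [(3S,5S)-3-hydroxy-5,9-dimethyl-5-(triethylsilyloxy)dec-8-en-1-yn-1-yl]phosphonate
Product: 8 diethyl [(1E,3S,5S)-3-hydroxy-5,9-dimethyl-5-(triethylsilyloxy)deca-1,8-dien-1-yl]phosphonate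
Conditions: NaAlH2(OCH2CH2OMe)2 (Red-Al), THF, −72 to −20 °C
Reagents that add atoms: none
Why: Alkoxide-directed trans-hydroalumination of the propargylic alcohol (hydride to C7, the β-carbon of the alkynylphosphonate) gives the (E)-vinylphosphonate on protonation.

Step 7
Reactants: 8 diethyl [(1E,3S,5S)-3-hydroxy-5,9-dimethyl-5-(triethylsilyloxy)deca-1,8-dien-1-yl]phosphonate
Product: 9 diethyl [(1E,3S,5S)-5,9-dimethyl-3,5-bis(triethylsilyloxy)deca-1,8-dien-1-yl]phosphonate
Conditions: TESCl, imidazole, DMF, 0 °C to RT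
Reagents that add atoms: chlorotriethylsilane CC[Si](Cl)(CC)CC
Why: Standard silylation of the secondary allylic alcohol keeps C6–O aprotic and bulky for the key step.

Step 8
Reactants: 9 diethyl [(1E,3S,5S)-5,9-dimethyl-3,5-bis(triethylsilyloxy)deca-1,8-dien-1-yl]phosphonate
Product: 10 diethyl [(1E,3S,5S)-5-methyl-8-oxo-3,5-bis(triethylsilyloxy)oct-1-en-1-yl]phosphonate
Conditions: O3, CH2Cl2, pyridine, −78 °C; PPh3
Reagents that add atoms: ozone [O-][O+]=O
Why: Ozonolysis is selective for the electron-rich trisubstituted alkene over the electron-poor vinylphosphonate and unveils the C1 aldehyde.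

Step 9
Reactants: 10 diethyl [(1E,3S,5S)-5-methyl-8-oxo-3,5-bis(triethylsilyloxy)oct-1-en-1-yl]phosphonate; 11 ethyl (triphenylphosphoranylidene)acetate
Product: 13 ethyl (2Z,6S,8S,9E)-10-(diethoxyphosphoryl)-2-iodo-6-methyl-6,8-bis(triethylsilyloxy)deca-2,9-dienoate, via iodo ylide 12 (not isolated)
Conditions: 11, N-iodosuccinimide, CH2Cl2, −20 °C; K2CO3; then 10, RT
Reagents that add atoms: N-iodosuccinimide O=C1CCC(=O)N1I
Why: Iodination of the stabilised ylide followed by Wittig olefination gives the α-iodoenoate with the aldehyde chain trans to the ester, which is the geometry of the later C1=C10 bond.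

Step 10
Reactants: 13 ethyl (2Z,6S,8S,9E)-10-(diethoxyphosphoryl)-2-iodo-6-methyl-6,8-bis(triethylsilyloxy)deca-2,9-dienoate; 14 (1,3-dioxolan-2-ylmethyl)zinc bromide
Product: 15 ethyl (2E,6S,8S,9E)-10-(diethoxyphosphoryl)-2-(1,3-dioxolan-2-ylmethyl)-6-methyl-6,8-bis(triethylsilyloxy)deca-2,9-dienoate
Conditions: Pd(PPh3)4 (5 mol %), THF, 50 °C
Reagents that add atoms: none
Why: Negishi cross-coupling of the alkenyl iodide with the alkylzinc reagent proceeds with retention of alkene geometry and brings in C9 and C8 (as the acetal), cis to C2.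

Step 11
Reactants: 15 ethyl (2E,6S,8S,9E)-10-(diethoxyphosphoryl)-2-(1,3-dioxolan-2-ylmethyl)-6-methyl-6,8-bis(triethylsilyloxy)deca-2,9-dienoate
Product: 16 diethyl [(1E,3S,5S,8E)-9-(1,3-dioxolan-2-ylmethyl)-10-hydroxy-5-methyl-3,5-bis(triethylsilyloxy)deca-1,8-dien-1-yl]phosphonate
Conditions: i-Bu2AlH (2.2 equiv), CH2Cl2, −78 °C
Reagents that add atoms: none
Why: 1,2-Reduction of the conjugated ester to the allylic alcohol (C14) by the aluminium hydride at low temperature leaves phosphonate, acetal and silyl ethers intact.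

Step 12
Reactants: 16 diethyl [(1E,3S,5S,8E)-9-(1,3-dioxolan-2-ylmethyl)-10-hydroxy-5-methyl-3,5-bis(triethylsilyloxy)deca-1,8-dien-1-yl]phosphonate
Product: 17 (2E,6S,8S,9E)-10-(diethoxyphosphoryl)-2-(1,3-dioxolan-2-ylmethyl)-6-methyl-6,8-bis(triethylsilyloxy)deca-2,9-dien-1-yl acetate
Conditions: Ac2O, pyridine, DMAP (cat.), CH2Cl2, 0 °C
Reagents that add atoms: acetic anhydride CC(=O)OC(C)=O
Why: Acetylation of the primary allylic alcohol installs the C14 acetate of the target.

Step 13
Reactants: 17 (2E,6S,8S,9E)-10-(diethoxyphosphoryl)-2-(1,3-dioxolan-2-ylmethyl)-6-methyl-6,8-bis(triethylsilyloxy)deca-2,9-dien-1-yl acetate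
Product: 18 (2E,6S,8S,9E)-10-(diethoxyphosphoryl)-6-methyl-2-(2-oxoethyl)-6,8-bis(triethylsilyloxy)deca-2,9-dien-1-yl acetate
Conditions: TESOTf, 2,4,6-collidine, CH2Cl2, 0 °C; then H2O
Reagents that add atoms: water O
Why: Silyl triflate/collidine acetal cleavage through a collidinium intermediate frees the C8 aldehyde under non-acidic conditions, which spares the silyl ethers and limits migration of the β,γ-double bond into conjugation.

Step 14
Reactants: 18 (2E,6S,8S,9E)-10-(diethoxyphosphoryl)-6-methyl-2-(2-oxoethyl)-6,8-bis(triethylsilyloxy)deca-2,9-dien-1-yl acetate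
Product: 19 (2E,6S,8S,9E)-2-[2-chloro-2-(phenoxycarbonyloxy)ethyl]-10-(diethoxyphosphoryl)-6-methyl-6,8-bis(triethylsilyloxy)deca-2,9-dien-1-yl acetate (both C8 epimers)
Conditions: PhOCOCl (1.5 equiv), pyridine (10 mol %), CH2Cl2, 0 °C to RT; used crude
Reagents that add atoms: phenyl chloroformate O=C(Cl)Oc1ccccc1
Why: Pyridine-catalysed addition of the chloroformate across the aldehyde C=O (chloride to carbon, acyl to oxygen) gives the 1-chloroalkyl carbonate and places the future lactone carbonyl carbon C12 on O8, with the C8 center formed as a mixture that is erased in step 15.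

Step 15
Reactants: 19 (2E,6S,8S,9E)-2-[2-chloro-2-(phenoxycarbonyloxy)ethyl]-10-(diethoxyphosphoryl)-6-methyl-6,8-bis(triethylsilyloxy)deca-2,9-dien-1-yl acetate
Product: 22 (4S,6S,7S,8R)-14-acetoxy-11-(diethoxyphosphoryl)-4,6-bis(triethylsilyloxy)germacr-1(10)-en-12,8-olide (C11 epimers), via iodo carbonate 20 (not isolated), via cyclised phosphonate carbanion 21 (not isolated)
Conditions: NaI, MeCN, 40 °C; evaporate; then syringe-pump addition in THF to SmI2 (2.5 equiv), THF, 2 mM, −20 °C to RT; aq. NH4Cl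
Reagents that add atoms: none
Why: Proposed new method: single-electron reduction of the C8–I bond of 20 by SmI2 gives the α-(phenoxycarbonyloxy)alkyl radical, which adds to C7, the β-carbon of the (E)-vinylphosphonate, in a 10-exo-trig closure of ring A; the α-phosphonyl radical is reduced by a second SmI2 to the samarium-bound carbanion 21, whose C11 attacks the carbonate carbon C12 in a 5-exo-trig addition–elimination that expels phenoxide and closes ring B. The closest known reaction types are SmI2-mediated radical cyclisation/anionic acylation cascades (radical–polar crossover), Giese-type radical macrocyclisations onto activated alkenes and the Dieckmann-type acylation of phosphonate carbanions by carbonates. C7 is controlled by the allylic C6 center: the C6–O bond lies anti to the forming C7–C8 bond, so the radical enters anti to the silyloxy group and the (6S) ether gives (7S). C8 is set in the same bond formation: trivalent samarium bridging the carbonate and phosphoryl oxygens holds O8 gauche to C11 while the ring arms C9 and C6 stay anti, the arrangement that leads to the trans-fused lactone (8R); C11 forms as a mixture and is erased in step 16. The step needs ring closure to outrun reduction of the C8 radical and intermolecular addition, which slow addition at high dilution, the cis disposition of C2 and C9 on the C1=C10 alkene and the polarised acceptor are meant to secure; the phosphonate directs attack to C7 and not C11.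

Step 16
Reactants: 22 (4S,6S,7S,8R)-14-acetoxy-11-(diethoxyphosphoryl)-4,6-bis(triethylsilyloxy)germacr-1(10)-en-12,8-olide
Product: 23 (4S,6S,7S,8R)-14-acetoxy-4,6-bis(triethylsilyloxy)germacra-1(10),11(13)-dien-12,8-olide
Conditions: 37% aq. HCHO, K2CO3, THF, 0 °C, 30 min
Reagents that add atoms: formaldehyde C=O
Why: Horner–Wadsworth–Emmons reaction of the phosphonate-stabilised lactone enolate with formaldehyde forms the C11=C13 methylene and removes the C11 stereocenter.

Step 17
Reactants: 23 (4S,6S,7S,8R)-14-acetoxy-4,6-bis(triethylsilyloxy)germacra-1(10),11(13)-dien-12,8-olide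
Product: 24 (4S,6S,7R,8R)-14-acetoxy-4,6-dihydroxygermacra-1(10),11(13)-dien-12,8-olide (6-epimer of the target alcohol; the C7 geometry is unchanged, only its descriptor)
Conditions: HF·pyridine, pyridine, THF, 0 °C to RT
Reagents that add atoms: none
Why: Fluoride-mediated desilylation frees the C6 and C4 hydroxyls, while acetate and methylene lactone are stable to buffered HF.

Step 18
Reactants: 25 ethyl but-2-ynoate
Product: 27 ethyl (2Z)-2-(hydroxymethyl)but-2-enoate, via alkenylalane 26 (not isolated)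
Conditions: i-Bu2AlH, N-methylmorpholine N-oxide, THF, 0 °C; then HCHO (gas), −30 °C to RT
Reagents that add atoms: formaldehyde C=O
Why: syn-Hydroalumination of the ynoate puts aluminium on C2 cis to the C3 hydrogen, and addition of the alkenylalane to formaldehyde with retention gives the (Z)-alkene (methyl cis to the ester).

Step 19
Reactants: 27 ethyl (2Z)-2-(hydroxymethyl)but-2-enoate
Product: 28 (2Z)-2-(hydroxymethyl)but-2-enoic acid
Conditions: LiOH, THF/H2O, 0 °C to RT; then 1 M HCl
Reagents that add atoms: water O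
Why: Saponification of the ethyl ester at low temperature leaves the (Z)-alkene unisomerised.

Step 20
Reactants: 28 (2Z)-2-(hydroxymethyl)but-2-enoic acid
Product: 29 (2Z)-2-(acetoxymethyl)but-2-enoic acid
Conditions: Ac2O, pyridine, 0 °C to RT; aqueous work-up
Reagents that add atoms: acetic anhydride CC(=O)OC(C)=O
Why: Acetylation of the primary alcohol, with the transient mixed anhydride of the acid hydrolysed on work-up.

Step 21
Reactants: 24 (4S,6S,7R,8R)-14-acetoxy-4,6-dihydroxygermacra-1(10),11(13)-dien-12,8-olide; 29 (2Z)-2-(acetoxymethyl)but-2-enoic acid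
Product: 30 CNP0280960.1, (4S,6R,7S,8R)-14-acetoxy-6-{[(2Z)-2-(acetoxymethyl)but-2-enoyl]oxy}-4-hydroxygermacra-1(10),11(13)-dien-12,8-olide
Conditions: PPh3, DIAD, THF/toluene, 0 °C to RT
Reagents that add atoms: none
Why: Mitsunobu esterification, in which the C6 oxyphosphonium ion is displaced by the carboxylate with inversion, turns (6S) into the (6R) ester of the target while the tertiary C4 hydroxyl does not react.

Compound list
1 | geraniol, (2E)-3,7-dimethylocta-2,6-dien-1-ol | CC(C)=CCC/C(C)=C/CO | starting material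
2 | (2S,3S)-2,3-epoxygeraniol | OC[C@@H]1O[C@@]1(C)CCC=C(C)C | intermediate
3 | (3S)-3,7-dimethyloct-6-ene-1,3-diol | OCC[C@@](C)(O)CCC=C(C)C | intermediate
4 | (3S)-3,7-dimethyl-1,3-bis(triethylsilyloxy)oct-6-ene | CC[Si](CC)(CC)OCC[C@@](C)(O[Si](CC)(CC)CC)CCC=C(C)C | intermediate
5 | (3S)-3,7-dimethyl-3-(triethylsilyloxy)oct-6-enal | O=CC[C@@](C)(O[Si](CC)(CC)CC)CCC=C(C)C | intermediate
6 | diethyl ethynylphosphonate | C#CP(=O)(OCC)OCC | starting material
7 | diethyl [(3S,5S)-3-hydroxy-5,9-dimethyl-5-(triethylsilyloxy)dec-8-en-1-yn-1-yl]phosphonate | CCOP(=O)(OCC)C#C[C@@H](O)C[C@@](C)(O[Si](CC)(CC)CC)CCC=C(C)C | intermediate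
8 | diethyl [(1E,3S,5S)-3-hydroxy-5,9-dimethyl-5-(triethylsilyloxy)deca-1,8-dien-1-yl]phosphonate | CCOP(=O)(OCC)/C=C/[C@@H](O)C[C@@](C)(O[Si](CC)(CC)CC)CCC=C(C)C | intermediate
9 | diethyl [(1E,3S,5S)-5,9-dimethyl-3,5-bis(triethylsilyloxy)deca-1,8-dien-1-yl]phosphonate | CCOP(=O)(OCC)/C=C/[C@@H](O[Si](CC)(CC)CC)C[C@@](C)(O[Si](CC)(CC)CC)CCC=C(C)C | intermediate
10 | diethyl [(1E,3S,5S)-5-methyl-8-oxo-3,5-bis(triethylsilyloxy)oct-1-en-1-yl]phosphonate | CCOP(=O)(OCC)/C=C/[C@@H](O[Si](CC)(CC)CC)C[C@@](C)(O[Si](CC)(CC)CC)CCC=O | intermediate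
11 | ethyl (triphenylphosphoranylidene)acetate | CCOC(=O)C=P(c1ccccc1)(c1ccccc1)c1ccccc1 | starting material
12 | ethyl iodo(triphenylphosphoranylidene)acetate | CCOC(=O)C(I)=P(c1ccccc1)(c1ccccc1)c1ccccc1 | intermediate (not isolated)
13 | ethyl (2Z,6S,8S,9E)-10-(diethoxyphosphoryl)-2-iodo-6-methyl-6,8-bis(triethylsilyloxy)deca-2,9-dienoate | CCOP(=O)(OCC)/C=C/[C@@H](O[Si](CC)(CC)CC)C[C@@](C)(O[Si](CC)(CC)CC)CC/C=C(\I)C(=O)OCC | intermediate
14 | (1,3-dioxolan-2-ylmethyl)zinc bromide | Br[Zn]CC1OCCO1 | starting material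
15 | ethyl (2E,6S,8S,9E)-10-(diethoxyphosphoryl)-2-(1,3-dioxolan-2-ylmethyl)-6-methyl-6,8-bis(triethylsilyloxy)deca-2,9-dienoate | CCOP(=O)(OCC)/C=C/[C@@H](O[Si](CC)(CC)CC)C[C@@](C)(O[Si](CC)(CC)CC)CC/C=C(\CC1OCCO1)C(=O)OCC | intermediate
16 | diethyl [(1E,3S,5S,8E)-9-(1,3-dioxolan-2-ylmethyl)-10-hydroxy-5-methyl-3,5-bis(triethylsilyloxy)deca-1,8-dien-1-yl]phosphonate | CCOP(=O)(OCC)/C=C/[C@@H](O[Si](CC)(CC)CC)C[C@@](C)(O[Si](CC)(CC)CC)CC/C=C(\CC1OCCO1)CO | intermediate
17 | (2E,6S,8S,9E)-10-(diethoxyphosphoryl)-2-(1,3-dioxolan-2-ylmethyl)-6-methyl-6,8-bis(triethylsilyloxy)deca-2,9-dien-1-yl acetate | CCOP(=O)(OCC)/C=C/[C@@H](O[Si](CC)(CC)CC)C[C@@](C)(O[Si](CC)(CC)CC)CC/C=C(\CC1OCCO1)COC(C)=O | intermediate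
18 | (2E,6S,8S,9E)-10-(diethoxyphosphoryl)-6-methyl-2-(2-oxoethyl)-6,8-bis(triethylsilyloxy)deca-2,9-dien-1-yl acetate | CCOP(=O)(OCC)/C=C/[C@@H](O[Si](CC)(CC)CC)C[C@@](C)(O[Si](CC)(CC)CC)CC/C=C(\CC=O)COC(C)=O | intermediate
19 | (2E,6S,8S,9E)-2-[2-chloro-2-(phenoxycarbonyloxy)ethyl]-10-(diethoxyphosphoryl)-6-methyl-6,8-bis(triethylsilyloxy)deca-2,9-dien-1-yl acetate, both epimers at the chlorinated carbon (C8) | CCOP(=O)(OCC)/C=C/[C@@H](O[Si](CC)(CC)CC)C[C@@](C)(O[Si](CC)(CC)CC)CC/C=C(\CC(Cl)OC(=O)Oc1ccccc1)COC(C)=O | intermediate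
20 | iodo analogue of 19, 2-[2-iodo-2-(phenoxycarbonyloxy)ethyl] compound | CCOP(=O)(OCC)/C=C/[C@@H](O[Si](CC)(CC)CC)C[C@@](C)(O[Si](CC)(CC)CC)CC/C=C(\CC(I)OC(=O)Oc1ccccc1)COC(C)=O | intermediate (not isolated)
21 | ten-membered-ring C11 carbanion (samarium-bound) bearing the C8 phenyl carbonate, (4S,6S,7S,8R) | O=C(Oc1ccccc1)O[C@@H]2C/C(COC(C)=O)=C\CC[C@](C)(O[Si](CC)(CC)CC)C[C@H](O[Si](CC)(CC)CC)[C@H]2[CH-]P(=O)(OCC)OCC | intermediate (not isolated)
22 | (4S,6S,7S,8R)-14-acetoxy-11-(diethoxyphosphoryl)-4,6-bis(triethylsilyloxy)germacr-1(10)-en-12,8-olide, C11 epimers, C2 and C9 cis on the ring alkene | CCOP(=O)(OCC)C1C(=O)O[C@@H]2C/C(COC(C)=O)=C\CC[C@](C)(O[Si](CC)(CC)CC)C[C@H](O[Si](CC)(CC)CC)[C@@H]12 | intermediate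
23 | (4S,6S,7S,8R)-14-acetoxy-4,6-bis(triethylsilyloxy)germacra-1(10),11(13)-dien-12,8-olide | C=C1C(=O)O[C@@H]2C/C(COC(C)=O)=C\CC[C@](C)(O[Si](CC)(CC)CC)C[C@H](O[Si](CC)(CC)CC)[C@@H]12 | intermediate
24 | (4S,6S,7R,8R)-14-acetoxy-4,6-dihydroxygermacra-1(10),11(13)-dien-12,8-olide | C=C1C(=O)O[C@@H]2C/C(COC(C)=O)=C\CC[C@](C)(O)C[C@H](O)[C@@H]12 | intermediate
25 | ethyl but-2-ynoate | CC#CC(=O)OCC | starting material
26 | ethyl (2E)-2-(diisobutylalumanyl)but-2-enoate (methyl cis to the ester) | C/C=C(\C(=O)OCC)[Al](CC(C)C)CC(C)C | intermediate (not isolated)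
27 | ethyl (2Z)-2-(hydroxymethyl)but-2-enoate | C/C=C(\C(=O)OCC)CO | intermediate
28 | (2Z)-2-(hydroxymethyl)but-2-enoic acid | C/C=C(\C(=O)O)CO | intermediate
29 | (2Z)-2-(acetoxymethyl)but-2-enoic acid | C/C=C(\C(=O)O)COC(C)=O | intermediate
30 | CNP0280960.1, (4S,6R,7S,8R)-14-acetoxy-6-{[(2Z)-2-(acetoxymethyl)but-2-enoyl]oxy}-4-hydroxygermacra-1(10),11(13)-dien-12,8-olide | C=C1C(=O)O[C@@H]2C/C(COC(C)=O)=C\CC[C@](C)(O)C[C@@H](OC(=O)/C(=C\C)COC(C)=O)[C@@H]12 | target

Total step count: 21. Longest linear sequence: 18 steps (steps 1–17 and 21).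

Steps most likely to fail

1. Step 15 (bears the label "Proposed new method:"). The C8 radical may be reduced to the organosamarium, or undergo 1,5-hydrogen transfer from the allylic C2 position, before the ten-membered ring closes. The carbanion may be protonated before it acylates, or the ring fusion may come out cis. The fallback separates the two bond formations with known chemistry and sets out from 19. Bu3SnH and AIBN are added by syringe pump to 19 in benzene at 80 °C (1 mM), a tin hydride chain macrocyclisation with hydrogen-atom transfer to the C11 radical. This gives the ten-membered (diethoxyphosphoryl)methyl phenyl carbonate F1. LiN(SiMe3)2 (2.2 equiv) in THF at −78 to 0 °C then forms the phosphonate carbanion, which is acylated by the carbonate in a Dieckmann-type closure, and the route is rejoined at 22.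

2. Step 21. The hindered C6 hydroxyl may fail to form the oxyphosphonium ion, elimination toward C5 may compete, or the phosphine may add to the methylene lactone. The fallback sets out from 24. MsCl and Et3N in CH2Cl2 at −20 °C give the 6-O-mesylate F2, with the tertiary hydroxyl untouched. Displacement with the caesium salt of 29 (Cs2CO3, 18-crown-6, toluene, 70 °C) proceeds with inversion and comes back to the route at 30.

3. Step 5. Facial selectivity may be poor with this electron-poor alkyne, or aldol self-condensation of 5 may compete. The fallback sets out from 5. The lithium acetylide of 6 (LiN(SiMe3)2, THF, −78 °C) adds without stereocontrol to give the C3-epimeric carbinols F3. Dess–Martin periodinane (NaHCO3, CH2Cl2) gives the ynone F4. Noyori transfer hydrogenation with RuCl[(S,S)-TsDPEN](p-cymene) and HCO2H/Et3N then sets the (6S) carbinol by reagent control and returns to 7.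

Further compounds
F1 | step 15 | (4S,6S,7S,8R)-14-acetoxy-12-nor-11-(diethoxyphosphoryl)-8-(phenoxycarbonyloxy)-4,6-bis(triethylsilyloxy)germacr-1(10)-ene, the cyclodecene bearing CH2P(O)(OEt)2 on C7 | O=C(Oc1ccccc1)O[C@@H]2C/C(COC(C)=O)=C\CC[C@](C)(O[Si](CC)(CC)CC)C[C@H](O[Si](CC)(CC)CC)[C@H]2CP(=O)(OCC)OCC
F2 | step 21 | (4S,6S,7S,8R)-14-acetoxy-4-hydroxy-6-(methylsulfonyloxy)germacra-1(10),11(13)-dien-12,8-olide | C=C1C(=O)O[C@@H]2C/C(COC(C)=O)=C\CC[C@](C)(O)C[C@H](OS(C)(=O)=O)[C@@H]12
F3 | step 5 | diethyl [(5S)-3-hydroxy-5,9-dimethyl-5-(triethylsilyloxy)dec-8-en-1-yn-1-yl]phosphonate, C3 epimers | CCOP(=O)(OCC)C#CC(O)C[C@@](C)(O[Si](CC)(CC)CC)CCC=C(C)C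
F4 | step 5 | diethyl [(5S)-5,9-dimethyl-3-oxo-5-(triethylsilyloxy)dec-8-en-1-yn-1-yl]phosphonate | CCOP(=O)(OCC)C#CC(=O)C[C@@](C)(O[Si](CC)(CC)CC)CCC=C(C)C
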